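**Plan**

Numbering used throughout: C1 = prenyl bridgehead next to C8Me2, C2 = C–OMe, C3 = C–benzoyl, C4 = enone C=O, C5 = lavandulyl bridgehead, C6 = ring CH2, C7 = CH–prenyl, C9 = bridging C=O; ring A = C1–C2–C3–C4–C5–C9, ring B = C1–C8–C7–C6–C5–C9.
Retrosynthetic cuts, in order: C3–benzoyl; the two prenyl C=C bonds (back to allyl groups); C7–allyl (back to a C7 carboxyl); C4–C5 (opens ring A); C1–allyl; then ring B at C6–C7 and C9–C1, giving a 2-lavandulylacrylate (C6=C5–C9) and a 3,3-dimethylglutarate-derived bis-nucleophile (C7–C8–C1 carrying C2–C4).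
Enabling feature: the C9 ketone, its α-carbon C5 and the ring methylene C6 are an acrylate in disguise (acceptor at C6, acyl donor at C9). C7 and C1 lie 1,3 across the non-enolisable C8 and can both be made carbanionic: C7 by a temporary allyl ester, C1 as the γ-carbon of the ring A vinylogous ester (C4=O, C3=C2–OMe).
Forward order: ring B by a Michael–Claisen [3+3] union (step 10), C1 quaternary centre (step 11), ring A (step 12), C7 allyl (steps 13 and 14), double cross-metathesis and C3 benzoylation.
Stereochemistry: the lavandulyl centre comes from an Evans alkylation; C1 from a ligand-controlled Tsuji–Trost allylation whose allyl group is handed over from the C7 helper ester; C5 is forced by the bridge once C1 is fixed; C7 comes from exo-face radical allylation of the bicycle.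

Key step: step 10

Assumption: the (R,R) ligand in step 11 is taken to give the C1 configuration drawn (if its sense of induction on this enolate is the opposite, the (S,S) ligand is used); compounds 16 to 20 are carried as epimer mixtures at the acidic centres C5 and/or C7 (and C1 in 17), which are all reset later.

**Route**

Step 1
Reactants: 1 (S)-4-benzyl-1,3-oxazolidin-2-one; 2 3-methylbut-2-enoyl chloride
Product: 3 (S)-4-benzyl-3-(3-methylbut-2-enoyl)-1,3-oxazolidin-2-one
Conditions: n-BuLi, THF, −78 °C; then 2, −78 to 0 °C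
Reagents that add atoms: none
Why: N-acylation of the lithiated oxazolidinone by the acid chloride is the standard loading of the Evans auxiliary and creates no stereocentre.

Step 2
Reactants: 3 (S)-4-benzyl-3-(3-methylbut-2-enoyl)-1,3-oxazolidin-2-one; 4 1-bromo-3-methylbut-2-ene
Product: 5 (S)-4-benzyl-3-[(S)-5-methyl-2-(prop-1-en-2-yl)hex-4-enoyl]-1,3-oxazolidin-2-one
Conditions: NaN(SiMe3)2, THF, −78 °C; then 4, −78 to −30 °C
Reagents that add atoms: none
Why: Evans alkylation in its deconjugative form: γ-deprotonation gives the chelated (Z)-dienolate, which is alkylated at the α-carbon on the face away from the benzyl group, so that the lavandulyl stereocentre is set (S) and the double bond moves into the isopropenyl position.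

Step 3
Reactants: 5 (S)-4-benzyl-3-[(S)-5-methyl-2-(prop-1-en-2-yl)hex-4-enoyl]-1,3-oxazolidin-2-one
Product: 6 (S)-lavandulol, (S)-5-methyl-2-(prop-1-en-2-yl)hex-4-en-1-ol
Conditions: LiBH4, MeOH (1 equiv), Et2O, 0 °C
Reagents that add atoms: none
Why: Reductive removal of the Evans auxiliary by lithium borohydride, which reduces the exocyclic imide carbonyl selectively and should not enolise the stereocentre under these cold, weakly basic conditions.

Step 4
Reactants: 6 (S)-lavandulol
Product: 7 (S)-3-(iodomethyl)-2,6-dimethylhepta-1,5-diene (lavandulyl iodide)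
Conditions: PPh3, I2, imidazole, CH2Cl2, 0 °C to rt
Reagents that add atoms: iodine, [I][I]
Why: Appel-type iodination of the primary alcohol by SN2 displacement at the CH2 carbon, which does not involve the neighbouring stereocentre.

Step 5
Reactants: 7 (S)-lavandulyl iodide; 8 trimethyl phosphonoacetate
Product: 9 methyl (4R)-2-(dimethoxyphosphoryl)-7-methyl-4-(prop-1-en-2-yl)oct-6-enoate (both C2 epimers)
Conditions: NaH, THF/DMSO, 0 °C; then 7, 55 °C
Reagents that add atoms: none
Why: SN2 alkylation of the sodium phosphonoacetate carbanion by the primary iodide; the new phosphonate-bearing carbon forms as both epimers and becomes sp2 in step 6.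

Step 6
Reactants: 9 methyl (4R)-2-(dimethoxyphosphoryl)-7-methyl-4-(prop-1-en-2-yl)oct-6-enoate
Product: 10 methyl (R)-7-methyl-2-methylidene-4-(prop-1-en-2-yl)oct-6-enoate (2-lavandulylacrylate)
Conditions: 37% aq. HCHO, K2CO3, THF/H2O, 40 °C
Reagents that add atoms: formaldehyde, C=O
Why: Horner–Wadsworth–Emmons olefination with formaldehyde turns an α-alkyl phosphonoacetate into the 2-alkylacrylate and leaves the remote lavandulyl stereocentre untouched.

Step 7
Reactants: 11 3,3-dimethylglutaric anhydride
Product: 12 5-(allyloxy)-3,3-dimethyl-5-oxopentanoic acid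
Conditions: allyl alcohol (1.5 equiv), DMAP (cat.), Et3N, CH2Cl2, rt; aq. HCl work-up
Reagents that add atoms: allyl alcohol, C=CCO
Why: Nucleophile-catalysed alcoholysis of a symmetrical cyclic anhydride gives the half ester, and because the two carbonyls are equivalent no regiochemistry arises.

Step 8
Reactants: 12 5-(allyloxy)-3,3-dimethyl-5-oxopentanoic acid
Product: 14 7-allyl 1-methyl 5,5-dimethyl-3-oxoheptanedioate, via acyl imidazolide 13 (not isolated)
Conditions: CDI, THF, rt; then methyl potassium malonate, MgCl2, Et3N, THF, rt to 40 °C; aq. HCl work-up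
Reagents that add atoms: methyl potassium malonate, COC(=O)CC(=O)[O-].[K+]
Why: Masamune-type chain extension, in which the acyl imidazolide C-acylates the magnesium enolate of the malonate half ester and decarboxylation delivers the β-keto ester.

Step 9
Reactants: 14 7-allyl 1-methyl 5,5-dimethyl-3-oxoheptanedioate
Product: 15 7-allyl 1-methyl (E)-3-methoxy-5,5-dimethylhept-2-enedioate
Conditions: HC(OMe)3, p-TsOH·H2O (cat.), rt
Reagents that add atoms: trimethyl orthoformate, COC(OC)OC
Why: Acid-catalysed ketalisation of the ketone by the orthoformate followed by loss of methanol (enol ether formation) should give the thermodynamically preferred (E)-3-methoxy-2-enoate, in which the ester is cis to the chain carrying C1.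

Step 10
Reactants: 15 7-allyl 1-methyl (E)-3-methoxy-5,5-dimethylhept-2-enedioate; 10 methyl (R)-7-methyl-2-methylidene-4-(prop-1-en-2-yl)oct-6-enoate
Product: 17 allyl 3-[(E)-1,3-dimethoxy-3-oxoprop-1-en-1-yl]-2,2-dimethyl-5-[(2R)-5-methyl-2-(prop-1-en-2-yl)hex-4-en-1-yl]-4-oxocyclohexane-1-carboxylate (ring B ketone, stereoisomer mixture at ring positions 1, 3 and 5), via Michael adduct 16 (not isolated)
Conditions: LiN(i-Pr)2 (2.2 equiv), THF, −78 °C (15 added to the base); then 10, −78 °C; then t-BuOH (1.0 equiv), −78 to 0 °C; aq. NH4Cl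
Reagents that add atoms: none
Why: Double deprotonation of 15 gives a 1,3-bis-anion (allyl ester enolate at C7, vinylogous ester dienolate at C1) in which both ester carbonyls are masked as enolates, and the less delocalised, more basic C7 enolate adds to the unsubstituted terminus C6 of acrylate 10 in a Michael reaction (C6–C7). One equivalent of t-BuOH then protonates the new ester enolate at C5, the γ-carbon C1 of the remaining dienolate attacks the methyl ester carbonyl C9 with loss of methoxide (C9–C1), and the acidic C1–H of the product is removed so that the acylation should not reverse. The closest known reaction type is the consecutive Michael–Claisen [3+3] annulation that builds cyclohexane-1,3-diones and 2-acylcyclohexanones from enolates and acrylates, combined with the γ-acylation of 3-methoxy-2-enoate dienolates. Ring B is closed by the second event as a 6-(enolexo)-exo-trig Dieckmann-type acylation, the Michael step being intermolecular. The new stereocentres C1, C5 and C7 each carry an acidic hydrogen and are deliberately formed as equilibrating mixtures, since C1 is fixed in step 11, C5 in step 12 and C7 in step 14. The selectivity needed is site selectivity (C7 to C6, C1 to C9, and C1 rather than the α-carbon C3): it rests on the usual order of dianion reactivity, on the 1,3-spacing through quaternary C8 (the crossed acylations C7 to C9 or C5 to the allyl ester would make four-membered rings) and on the γ-preference of β-alkoxy dienolates.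

Step 11
Reactants: 17 ring B ketone (allyl ester)
Product: 18 3-allyl-3-[(E)-1,3-dimethoxy-3-oxoprop-1-en-1-yl]-2,2-dimethyl-5-[(2R)-5-methyl-2-(prop-1-en-2-yl)hex-4-en-1-yl]-4-oxocyclohexane-1-carboxylic acid (ring position 3 = C1 configured as in the target; epimers at positions 1 and 5)
Conditions: NaN(SiMe3)2 (1.0 equiv), THF, −78 °C; then Pd2(dba)3 (2.5 mol %), (R,R)-DACH-phenyl ligand N,N'-[(1R,2R)-cyclohexane-1,2-diyl]bis[2-(diphenylphosphanyl)benzamide] (7.5 mol %), toluene, −20 °C to rt; aq. HCl work-up
Reagents that add atoms: none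
Why: Tsuji–Trost asymmetric allylic alkylation: zerovalent palladium ionises the allyl ester of a second molecule to a π-allylpalladium carboxylate and the sodium enolate of the doubly activated C1–H attacks the allyl terminus from the face left open by the chiral diphosphine, which should set the C1 quaternary centre under ligand control while the helper ester at C7 is unmasked as the acid.

Step 12
Reactants: 18 C1-allylated keto acid
Product: 19 1-allyl-2-methoxy-8,8-dimethyl-5-[(2R)-5-methyl-2-(prop-1-en-2-yl)hex-4-en-1-yl]-4,9-dioxobicyclo[3.3.1]non-2-ene-7-carboxylic acid (C1 and C5 as in the target; both C7 epimers)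
Conditions: LiN(SiMe3)2 (2.3 equiv), THF, −78 to 0 °C; aq. HCl work-up
Reagents that add atoms: none
Why: Dieckmann condensation (6-exo-trig): the enolate at C5, the only remaining α-CH of the C9 ketone, adds to the ester carbonyl C4 held cis to C1 on the enol ether and expels methoxide, and because C9 must bridge C1 and C5 the new C5 quaternary centre can form in one configuration only, dictated by C1.

Step 13
Reactants: 19 bicyclic carboxylic acid
Product: 20 1,3-dioxoisoindolin-2-yl ester of 19 (N-acyloxyphthalimide)
Conditions: N-hydroxyphthalimide, N,N'-diisopropylcarbodiimide, DMAP (cat.), CH2Cl2, rt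
Reagents that add atoms: N-hydroxyphthalimide, O=C1c2ccccc2C(=O)N1O
Why: Carbodiimide esterification of the acid with N-hydroxyphthalimide gives the redox-active ester needed for radical decarboxylation and changes no stereocentre.

Step 14
Reactants: 20 N-acyloxyphthalimide
Product: 21 1,7-diallyl-2-methoxy-8,8-dimethyl-5-[(2R)-5-methyl-2-(prop-1-en-2-yl)hex-4-en-1-yl]bicyclo[3.3.1]non-2-ene-4,9-dione (7-allyl exo, equatorial on chair ring B)
Conditions: Ru(bpy)3Cl2 (2 mol %), Hantzsch ester (1.5 equiv), i-Pr2NEt, allyl phenyl sulfone (5 equiv), CH2Cl2, blue LEDs, rt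
Reagents that add atoms: allyl phenyl sulfone, C=CCS(=O)(=O)c1ccccc1
Why: Photoredox decarboxylative allylation: single-electron reduction of the N-acyloxyphthalimide releases CO2 and the secondary C7 radical, which adds to the allyl sulfone and expels the sulfonyl radical, and since the endo face of C7 is shielded by the C2–C3–C4 bridge of ring A the allyl group should enter exo, so that both C7 epimers converge on the equatorial 7-substituent.

Step 15
Reactants: 21 1,7-diallyl bicycle
Product: 22 2-methoxy-8,8-dimethyl-1,7-bis(3-methylbut-2-en-1-yl)-5-[(2R)-5-methyl-2-(prop-1-en-2-yl)hex-4-en-1-yl]bicyclo[3.3.1]non-2-ene-4,9-dione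
Conditions: second-generation Grubbs catalyst RuCl2(=CHPh)(H2IMes)(PCy3) (10 mol %), 2-methyl-2-butene/CH2Cl2, 40 °C
Reagents that add atoms: 2-methyl-2-butene, CC=C(C)C
Why: Olefin cross-metathesis of the two monosubstituted allyl groups with excess 2-methyl-2-butene gives both prenyl groups, while the trisubstituted and 1,1-disubstituted alkenes of the lavandulyl group are degenerate or unreactive partners and no stereocentre is touched.

Step 16
Reactants: 22 3-unsubstituted methoxy enone
Product: 23 target, 3-benzoyl-2-methoxy-8,8-dimethyl-1,7-bis(3-methylbut-2-en-1-yl)-5-[(2R)-5-methyl-2-(prop-1-en-2-yl)hex-4-en-1-yl]bicyclo[3.3.1]non-2-ene-4,9-dione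
Conditions: lithium 2,2,6,6-tetramethylpiperidide (from the amine and n-BuLi), THF, −78 °C; then PhCOCl, −78 °C
Reagents that add atoms: benzoyl chloride, O=C(Cl)c1ccccc1
Why: Vinylic lithiation of the β-methoxy enone at C3, the only acidic CH left because both bridgeheads are quaternary, followed by C-acylation with benzoyl chloride installs the benzoyl group without forming a stereocentre.

**Compound list**

1 | (S)-4-benzyl-1,3-oxazolidin-2-one | O=C1N[C@@H](Cc2ccccc2)CO1 | starting material
2 | 3-methylbut-2-enoyl chloride | CC(C)=CC(=O)Cl | starting material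
3 | (S)-4-benzyl-3-(3-methylbut-2-enoyl)-1,3-oxazolidin-2-one | CC(C)=CC(=O)N1[C@@H](Cc2ccccc2)COC1=O | intermediate
4 | 1-bromo-3-methylbut-2-ene (prenyl bromide) | CC(C)=CCBr | starting material
5 | (S)-4-benzyl-3-[(S)-5-methyl-2-(prop-1-en-2-yl)hex-4-enoyl]-1,3-oxazolidin-2-one | C=C(C)[C@H](CC=C(C)C)C(=O)N1[C@@H](Cc2ccccc2)COC1=O | intermediate
6 | (S)-lavandulol, (S)-5-methyl-2-(prop-1-en-2-yl)hex-4-en-1-ol | C=C(C)[C@H](CC=C(C)C)CO | intermediate
7 | (S)-3-(iodomethyl)-2,6-dimethylhepta-1,5-diene | C=C(C)[C@H](CC=C(C)C)CI | intermediate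
8 | trimethyl phosphonoacetate | COC(=O)CP(=O)(OC)OC | starting material
9 | methyl (4R)-2-(dimethoxyphosphoryl)-7-methyl-4-(prop-1-en-2-yl)oct-6-enoate (C2 epimers) | C=C(C)[C@H](CC=C(C)C)CC(C(=O)OC)P(=O)(OC)OC | intermediate
10 | methyl (R)-7-methyl-2-methylidene-4-(prop-1-en-2-yl)oct-6-enoate | C=C(C)[C@H](CC=C(C)C)CC(=C)C(=O)OC | intermediate
11 | 3,3-dimethylglutaric anhydride | CC1(C)CC(=O)OC(=O)C1 | starting material
12 | 5-(allyloxy)-3,3-dimethyl-5-oxopentanoic acid | C=CCOC(=O)CC(C)(C)CC(=O)O | intermediate
13 | allyl 5-(imidazol-1-yl)-3,3-dimethyl-5-oxopentanoate | C=CCOC(=O)CC(C)(C)CC(=O)n1ccnc1 | intermediate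
14 | 7-allyl 1-methyl 5,5-dimethyl-3-oxoheptanedioate | C=CCOC(=O)CC(C)(C)CC(=O)CC(=O)OC | intermediate
15 | 7-allyl 1-methyl (E)-3-methoxy-5,5-dimethylhept-2-enedioate | C=CCOC(=O)CC(C)(C)C/C(OC)=C\C(=O)OC | intermediate
16 | 7-allyl 1-methyl (E)-3-methoxy-6-[(4R)-2-(methoxycarbonyl)-7-methyl-4-(prop-1-en-2-yl)oct-6-en-1-yl]-5,5-dimethylhept-2-enedioate (open-chain Michael adduct, epimers at the two new CH centres) | C=C(C)[C@H](CC=C(C)C)CC(C(=O)OC)CC(C(=O)OCC=C)C(C)(C)C/C(OC)=C\C(=O)OC | intermediate
17 | allyl 3-[(E)-1,3-dimethoxy-3-oxoprop-1-en-1-yl]-2,2-dimethyl-5-[(2R)-5-methyl-2-(prop-1-en-2-yl)hex-4-en-1-yl]-4-oxocyclohexane-1-carboxylate (stereoisomer mixture at ring positions 1, 3, 5) | C=C(C)[C@H](CC=C(C)C)CC1CC(C(=O)OCC=C)C(C)(C)C(C1=O)/C(OC)=C\C(=O)OC | intermediate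
18 | 3-allyl-3-[(E)-1,3-dimethoxy-3-oxoprop-1-en-1-yl]-2,2-dimethyl-5-[(2R)-5-methyl-2-(prop-1-en-2-yl)hex-4-en-1-yl]-4-oxocyclohexane-1-carboxylic acid (position 3 defined; epimers at 1 and 5) | C=C(C)[C@H](CC=C(C)C)CC1CC(C(=O)O)C(C)(C)[C@@](CC=C)(C1=O)/C(OC)=C\C(=O)OC | intermediate
19 | 1-allyl-2-methoxy-8,8-dimethyl-5-[(2R)-5-methyl-2-(prop-1-en-2-yl)hex-4-en-1-yl]-4,9-dioxobicyclo[3.3.1]non-2-ene-7-carboxylic acid (C7 epimers) | C=C(C)[C@H](CC=C(C)C)C[C@@]12CC(C(=O)O)C(C)(C)[C@@](CC=C)(C1=O)C(OC)=CC2=O | intermediate
20 | 1,3-dioxoisoindolin-2-yl 1-allyl-2-methoxy-8,8-dimethyl-5-[(2R)-5-methyl-2-(prop-1-en-2-yl)hex-4-en-1-yl]-4,9-dioxobicyclo[3.3.1]non-2-ene-7-carboxylate (C7 epimers) | C=C(C)[C@H](CC=C(C)C)C[C@@]12CC(C(=O)ON3C(=O)c4ccccc4C3=O)C(C)(C)[C@@](CC=C)(C1=O)C(OC)=CC2=O | intermediate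
21 | 1,7-diallyl-2-methoxy-8,8-dimethyl-5-[(2R)-5-methyl-2-(prop-1-en-2-yl)hex-4-en-1-yl]bicyclo[3.3.1]non-2-ene-4,9-dione (7-exo) | C=C(C)[C@H](CC=C(C)C)C[C@@]12C[C@@H](CC=C)C(C)(C)[C@@](CC=C)(C1=O)C(OC)=CC2=O | intermediate
22 | 2-methoxy-8,8-dimethyl-1,7-bis(3-methylbut-2-en-1-yl)-5-[(2R)-5-methyl-2-(prop-1-en-2-yl)hex-4-en-1-yl]bicyclo[3.3.1]non-2-ene-4,9-dione | C=C(C)[C@H](CC=C(C)C)C[C@@]12C[C@@H](CC=C(C)C)C(C)(C)[C@@](CC=C(C)C)(C1=O)C(OC)=CC2=O | intermediate
23 | 3-benzoyl-2-methoxy-8,8-dimethyl-1,7-bis(3-methylbut-2-en-1-yl)-5-[(2R)-5-methyl-2-(prop-1-en-2-yl)hex-4-en-1-yl]bicyclo[3.3.1]non-2-ene-4,9-dione | C=C(C)[C@H](CC=C(C)C)C[C@@]12C[C@@H](CC=C(C)C)C(C)(C)[C@@](CC=C(C)C)(C1=O)C(OC)=C(C(=O)c1ccccc1)C2=O | target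

**Step count and risks**

Total steps: 16 (steps 1 to 6 make the acrylate, steps 7 to 9 the bis-nucleophile, steps 10 to 16 the union and end game). Longest linear sequence: 13 steps (1 to 6, then 10 to 16).

Most likely to fail, step 10. The wrong carbanion may attack the acrylate (the C1 dienolate instead of the C7 enolate), or acylation may run through the α-carbon C3, or the acrylate may oligomerise. The fallback separates the two bond formations so that only one carbon nucleophile is present at a time. It sets out from 12 and 10. The dianion of 12 (LiN(i-Pr)2, 2.2 equiv, THF, −78 °C: carboxylate plus allyl ester enolate) is added to 10 to give the Michael adduct 5-(allyloxy)-4-[(4R)-2-(methoxycarbonyl)-7-methyl-4-(prop-1-en-2-yl)oct-6-en-1-yl]-3,3-dimethyl-5-oxopentanoic acid F1. This acid is chain-extended as in step 8 (CDI; methyl potassium malonate, MgCl2, Et3N) to 7-allyl 1-methyl 6-[(4R)-2-(methoxycarbonyl)-7-methyl-4-(prop-1-en-2-yl)oct-6-en-1-yl]-5,5-dimethyl-3-oxoheptanedioate F2. Enol ether formation as in step 9 then gives 16, now isolated, and LiN(i-Pr)2 (1.1 equiv, THF, −78 to 0 °C) closes ring B by the same γ-acylation. The route is rejoined at 17.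

Second, step 11. Facial selectivity of the allyl transfer may be poor at the crowded C1 enolate, which lies next to quaternary C8. The fallback gives up catalyst control and uses the lavandulyl stereocentre as an internal resolving handle. It sets out from 17. Allyl transfer with achiral Pd(PPh3)4 after NaN(SiMe3)2 should give 18 together with its C1 epimer F3. The mixture is cyclised under the conditions of step 12 to 19 and its diastereomer with the antipodal bicyclic core F4. These two differ in the 1,3-relationship between C5 and the adjacent side-chain stereocentre and should be separable by chromatography or crystallisation. The route is rejoined at 19.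

Third, step 12. The acylation may reverse through methoxide attack on the non-enolisable tricarbonyl product (retro-Claisen), or the hindered C5 enolate may fail to reach the deactivated vinylogous ester carbonyl. The fallback changes the acyl donor. It sets out from 18. Me2AlSEt (CH2Cl2, 0 °C to rt) converts the methyl ester into the S-ethyl thioester analogue of 18 F5, and LiN(SiMe3)2 (THF, −78 to 0 °C) then closes ring A by thio-Dieckmann cyclisation with loss of the poorly nucleophilic thiolate. The route is rejoined at 19.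

Further compounds
F1 | step 10 | 5-(allyloxy)-4-[(4R)-2-(methoxycarbonyl)-7-methyl-4-(prop-1-en-2-yl)oct-6-en-1-yl]-3,3-dimethyl-5-oxopentanoic acid | C=C(C)[C@H](CC=C(C)C)CC(C(=O)OC)CC(C(=O)OCC=C)C(C)(C)CC(=O)O
F2 | step 10 | 7-allyl 1-methyl 6-[(4R)-2-(methoxycarbonyl)-7-methyl-4-(prop-1-en-2-yl)oct-6-en-1-yl]-5,5-dimethyl-3-oxoheptanedioate | C=C(C)[C@H](CC=C(C)C)CC(C(=O)OC)CC(C(=O)OCC=C)C(C)(C)CC(=O)CC(=O)OC
F3 | step 11 | C1 epimer of 18 (opposite configuration at ring position 3) | C=C(C)[C@H](CC=C(C)C)CC1CC(C(=O)O)C(C)(C)[C@](CC=C)(C1=O)/C(OC)=C\C(=O)OC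
F4 | step 11 | diastereomer of 19 with the antipodal bicyclic core | C=C(C)[C@H](CC=C(C)C)C[C@]12CC(C(=O)O)C(C)(C)[C@](CC=C)(C1=O)C(OC)=CC2=O
F5 | step 12 | S-ethyl thioester analogue of 18 | C=C(C)[C@H](CC=C(C)C)CC1CC(C(=O)O)C(C)(C)[C@@](CC=C)(C1=O)/C(OC)=C\C(=O)SCC
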